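## Retrosynthetic overview

- The quinone comes from para-oxidation of a 3-methoxy-5-alkylphenol, the O-methylated alkylresorcinol that the polyketide pathway delivers before hydroxylation.
- The benzene ring (the only ring) comes from aldol closure and aromatization of an open-chain poly-β-carbonyl chain. The bond formed (terminal methyl carbon onto the starter-unit ketone) is the one alkylresorcinol synthase makes, and the chain is used without its carboxyl group.
- The methyl ether is already on the chain as an enol ether, so only one of the two resorcinol oxygens ends up methylated.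
- The open chain comes from C-acylation of the enolate of (E)-4-methoxypent-3-en-2-one (masked triketide) with the half-ester acid chloride of hexadecanedioic acid (starter unit).
- Ring order: one ring, closed in step 2 and oxidized to the quinone in step 3.

Assumption: the target has no stereocentre, so it is made as the single achiral compound drawn. The only stereo-element on the way is the (E) enol ether double bond of commercial 2, which disappears on aromatization.

## Route

Step 1
Reactants: 1 16-methoxy-16-oxohexadecanoic acid (monomethyl hexadecanedioate); 2 (E)-4-methoxypent-3-en-2-one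
Product: 5 methyl (19E)-20-methoxy-16,18-dioxohenicos-19-enoate, via acid chloride 3 (not isolated), via lithium enolate 4 (not isolated)
Conditions: (a) 1, (COCl)2 (1.3 equiv), cat. DMF, CH2Cl2, 0 °C to rt, evaporate; (b) 2 (2.2 equiv), LiN(SiMe3)2 (2.2 equiv), THF, −78 °C, then 3 in THF, −78 °C, 20 min; sat. aq. NH4Cl; quick column on Et3N-washed silica
Reagents that add atoms: none
Why: Crossed Claisen-type C-acylation of a kinetic lithium enolate with an acid chloride, the acylation used to make pyranone precursors from β-methoxy enones; the second equivalent of enolate deprotonates the 1,3-diketone as it forms and stops double acylation, the distal methyl ester is inert at −78 °C, the (E) geometry of 2 is carried over, and acylation at the γ-methyl instead would give a regioisomeric chain that closes to the same phenol.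

Step 2
Reactants: 5 methyl (19E)-20-methoxy-16,18-dioxohenicos-19-enoate
Product: 8 15-(3-hydroxy-5-methoxyphenyl)pentadecanoic acid, via cyclic aldol 6 (not isolated), via phenol ester 7 (not isolated)
Conditions: NaOMe (5 equiv), degassed MeOH (0.05 M), Ar, 65 °C; then H2O, 65 °C; 1 M HCl to pH 3, 0 °C
Reagents that add atoms: water, O
Why: Proposed new method: under methoxide the diketonate of 5 equilibrates through methanol with a small amount of the γ-deprotonated dienolate of the β-methoxy enone (C21, held cis to the C18 carbonyl by the (E) double bond), whose 6-(enolendo)-exo-trig vinylogous aldol addition to the free C16 ketone gives racemic 6, and loss of water plus enolization aromatizes it irreversibly to 7 before the added water saponifies the ester; methoxide attack on the enol ether or the ester is degenerate, so the single O-methyl group survives and the stereocentre of 6 is destroyed; the closest known reaction types are the base-mediated (Collie–Harris) aldol cyclization of 2,4,6-triketones to orcinol-type resorcinols and the methoxide-induced aromatization of enol-ether- or pyranone-masked poly-β-carbonyl chains.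

Step 3
Reactants: 8 15-(3-hydroxy-5-methoxyphenyl)pentadecanoic acid
Product: 9 15-(5-methoxy-3,6-dioxocyclohexa-1,4-dien-1-yl)pentadecanoic acid (target)
Conditions: (KSO3)2NO (Fremy's salt, 2.5 equiv), aq. KH2PO4 (pH 6)/acetone 2:1, rt, 3 h; H3PO4 to pH 3, CH2Cl2 extraction
Reagents that add atoms: potassium nitrosodisulfonate (Fremy's salt), [K+].[K+].[O-]S(=O)(=O)N([O])S(=O)(=O)[O-]
Why: Teuber oxidation, in which one nitroxyl radical abstracts the phenolic hydrogen and a second couples at the free position para to the OH (between OMe and the chain) before imidodisulfonate is lost to give the 2-methoxy-6-alkyl-1,4-benzoquinone, as established for 3-methoxy-5-alkylphenols; the carboxylate is inert and pH 6 spares the methoxyquinone.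

## Compound list

1 | 16-methoxy-16-oxohexadecanoic acid (monomethyl hexadecanedioate) | COC(=O)CCCCCCCCCCCCCCC(=O)O | starting material
2 | (E)-4-methoxypent-3-en-2-one | CC(=O)/C=C(\C)OC | starting material
3 | methyl 16-chloro-16-oxohexadecanoate | COC(=O)CCCCCCCCCCCCCCC(=O)Cl | intermediate
4 | lithium (3E)-4-methoxypenta-1,3-dien-2-olate | [Li+].[O-]C(=C)/C=C(\C)OC | intermediate
5 | methyl (19E)-20-methoxy-16,18-dioxohenicos-19-enoate | COC(=O)CCCCCCCCCCCCCCC(=O)CC(=O)/C=C(\C)OC | intermediate
6 | methyl 15-(1-hydroxy-3-methoxy-5-oxocyclohex-3-en-1-yl)pentadecanoate (racemic) | COC(=O)CCCCCCCCCCCCCCC1(O)CC(=O)C=C(OC)C1 | intermediate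
7 | methyl 15-(3-hydroxy-5-methoxyphenyl)pentadecanoate | COC(=O)CCCCCCCCCCCCCCc1cc(O)cc(OC)c1 | intermediate
8 | 15-(3-hydroxy-5-methoxyphenyl)pentadecanoic acid | OC(=O)CCCCCCCCCCCCCCc1cc(O)cc(OC)c1 | intermediate
9 | 15-(5-methoxy-3,6-dioxocyclohexa-1,4-dien-1-yl)pentadecanoic acid | COC1=CC(=O)C=C(CCCCCCCCCCCCCCC(=O)O)C1=O | target

## Step count and risks

Total step count: 3. Longest linear sequence: 3 (1 → 5 → 8 → 9).

Steps most likely to fail, most risky first:

Step 2. The vinylogous aldol may stall at the unreactive diketonate, and unreacted 5 then closes through oxygen to the pyranone on acidification. The enol ether may also be lost. The fallback sets out from 5 and comes back at 8. Compound 5 is deliberately closed with CF3CO2H in CH2Cl2 at rt (enol oxygen adds to C20, methanol leaves) to give methyl 15-(6-methyl-4-oxo-4H-pyran-2-yl)pentadecanoate F1. Heating F1 in degassed 4 M aqueous KOH opens the pyranone to the free 2,4,6-triketone, whose methyl terminus closes onto the chain ketone (Collie-type aldol) while the ester is saponified, giving 15-(3,5-dihydroxyphenyl)pentadecanoic acid F2. One of the two equivalent phenols of F2 is then methylated with Me2SO4 (1.0 equiv) in aqueous NaOH at 0 °C; the carboxylate is not alkylated in water, and the dimethyl ether and unchanged F2 are separated and recycled. This delivers 8.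

Step 1. O-acylation of the enolate or further acylation of the diketonate can erode the yield. The fallback sets out from 3 and comes back at 5, replacing acylation by aldol addition and oxidation. Compound 3 is reduced with LiAlH(OtBu)3 in THF at −78 °C to methyl 16-oxohexadecanoate F3. Adding F3 to lithium enolate 4 (1.2 equiv, THF, −78 °C) gives racemic methyl (19E)-16-hydroxy-20-methoxy-18-oxohenicos-19-enoate F4. Dess–Martin periodinane with NaHCO3 in CH2Cl2 oxidizes the β-hydroxy ketone to 5.

Step 3. The soap-like substrate may react sluggishly in the aqueous medium, and some ortho-quinone or over-oxidation is possible. The fallback sets out from 8 and comes back at 9, splitting the oxidation into para-hydroxylation and hydroquinone oxidation. Elbs oxidation of 8 with K2S2O8 in aqueous KOH at 0–20 °C gives the para-sulfate 15-[5-hydroxy-3-methoxy-2-(sulfooxy)phenyl]pentadecanoic acid F5. Hot dilute HCl hydrolyses it to 15-(2,5-dihydroxy-3-methoxyphenyl)pentadecanoic acid F6. FeCl3 in aqueous MeOH at rt oxidizes F6 to 9.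

## Further compounds

F1 | step 2 | methyl 15-(6-methyl-4-oxo-4H-pyran-2-yl)pentadecanoate | COC(=O)CCCCCCCCCCCCCCC1=CC(=O)C=C(C)O1
F2 | step 2 | 15-(3,5-dihydroxyphenyl)pentadecanoic acid | OC(=O)CCCCCCCCCCCCCCc1cc(O)cc(O)c1
F3 | step 1 | methyl 16-oxohexadecanoate | COC(=O)CCCCCCCCCCCCCCC=O
F4 | step 1 | methyl (19E)-16-hydroxy-20-methoxy-18-oxohenicos-19-enoate (racemic) | COC(=O)CCCCCCCCCCCCCCC(O)CC(=O)/C=C(\C)OC
F5 | step 3 | 15-[5-hydroxy-3-methoxy-2-(sulfooxy)phenyl]pentadecanoic acid | OC(=O)CCCCCCCCCCCCCCc1cc(O)cc(OC)c1OS(=O)(=O)O
F6 | step 3 | 15-(2,5-dihydroxy-3-methoxyphenyl)pentadecanoic acid | OC(=O)CCCCCCCCCCCCCCc1cc(O)cc(OC)c1O
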